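**Plan**
The two phenols and the aldehyde of the target are unmasked last (two methyl ethers, one diethyl acetal). The hexasubstituted benzene is then cut at C2–C3 and C1–C6.
This cut is possible because the ring is a symmetric four-carbon run C3(Br)–C4(O)–C5(O)–C6(Br) joined to the two-carbon unit C1(CHO)–C2(Br). A mirror-symmetric diene and one alkyne therefore give the ring with no regiochemical question.
Forward: 3,4-dimethoxythiophene is dibrominated and oxidised at sulfur to the thiophene 1,1-dioxide (diene). Propiolaldehyde diethyl acetal is brominated at the alkyne terminus (dienophile).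
Diels–Alder union of the two and loss of SO2 build the only ring, the benzene, with all six substituents in place. Acetal hydrolysis and BBr3 ether cleavage finish the synthesis.
Stereochemistry: the target is achiral and has no stereocentre. The two bridgehead centres of the transient cycloadduct vanish when SO2 leaves.

Key step: step 4

Remark: 3,4-dimethoxythiophene and 3,3-diethoxyprop-1-yne are taken as the commercial starting materials; dimethyldioxirane is used as a freshly prepared, titrated solution in acetone.

**Step 1**
Reactants: 1 3,4-dimethoxythiophene
Product: 3 2,5-dibromo-3,4-dimethoxythiophene, via 2-bromo-3,4-dimethoxythiophene 2 (not isolated)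
Conditions: NBS (2.05 equiv), DMF, 0 °C → rt, dark; used at once
Reagents that add atoms: N-bromosuccinimide (NBS), O=C1CCC(=O)N1Br
Why: Twofold electrophilic aromatic bromination at the two free α-positions, which are activated by the ring sulfur and the neighbouring methoxy groups, while NBS in DMF avoids strong acid and the β-positions are already occupied.

**Step 2**
Reactants: 3 2,5-dibromo-3,4-dimethoxythiophene
Product: 5 2,5-dibromo-3,4-dimethoxythiophene 1,1-dioxide, via dibromodimethoxythiophene 1-oxide 4 (not isolated)
Conditions: DMDO (3 equiv, acetone solution), CH2Cl2, −20 °C → rt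
Reagents that add atoms: dimethyldioxirane (DMDO), CC1(C)OO1
Why: Oxidation of a thiophene to its S,S-dioxide by two electrophilic oxygen transfers from the dioxirane under neutral conditions; the non-aromatic S-oxide 4 should be oxidised faster than 3, and the α-bromines shield the product from self-cycloaddition.

**Step 3**
Reactants: 6 3,3-diethoxyprop-1-yne
Product: 7 1-bromo-3,3-diethoxyprop-1-yne
Conditions: NBS (1.1 equiv), AgNO3 (10 mol %), acetone, rt, dark
Reagents that add atoms: N-bromosuccinimide (NBS), O=C1CCC(=O)N1Br
Why: AgNO3-catalysed electrophilic bromination of a terminal alkyne with NBS through the silver acetylide, a neutral process that leaves the diethyl acetal untouched.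

**Step 4**
Reactants: 5 2,5-dibromo-3,4-dimethoxythiophene 1,1-dioxide and 7 1-bromo-3,3-diethoxyprop-1-yne
Product: 9 1,2,4-tribromo-3-(diethoxymethyl)-5,6-dimethoxybenzene, via bridged sulfone adduct 8 (not isolated)
Conditions: 7 (2.5 equiv), o-xylene, 130 °C, N2 sweep, BHT (cat.)
Reagents that add atoms: none
Why: The s-cis-locked diene of 5 and the triple bond of 7 combine in a concerted suprafacial (4+2) cycloaddition that makes the future C2–C3 and C1–C6 bonds of the target and gives the 7-thiabicyclo[2.2.1]heptadiene dioxide 8, which at this temperature loses SO2 by a thermally allowed cheletropic extrusion and becomes the benzene 9. The closest known reaction type is the Diels–Alder/SO2-extrusion benzannulation of halogenated thiophene 1,1-dioxides with alkynes. The one ring of the target, the benzene, is closed by this intermolecular cycloaddition (both σ-bonds in one step, six-membered carbocycle) and is aromatised by the extrusion, so no separate oxidation is needed. No stereocentre is carried forward, because the two bridgehead centres of racemic 8 are destroyed when SO2 leaves. Regioselectivity is not required, since the diene has a mirror plane through sulfur and either orientation of 7 gives the same ring; the step needs chemoselectivity (cycloaddition outrunning self-reaction of 5 and thermal loss of 7), which the 2,5-bromines of the sulfone, the excess of 7 and the radical inhibitor are meant to secure. Electronically the sulfone lowers the diene LUMO towards the bromine-raised HOMO of the alkyne while the methoxy groups lift the diene HOMO, so either frontier pairing can contribute with this weakly polarised dienophile.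

**Step 5**
Reactants: 9 1,2,4-tribromo-3-(diethoxymethyl)-5,6-dimethoxybenzene
Product: 10 2,3,6-tribromo-4,5-dimethoxybenzaldehyde
Conditions: 2 M HCl (aq), THF, 40 °C
Reagents that add atoms: water, O
Why: Acid-catalysed acetal hydrolysis through the oxocarbenium ion, helped by relief of the crowding between the diethoxymethyl group and its two ortho bromines; aryl methyl ethers and aryl bromides are inert to dilute aqueous acid.

**Step 6**
Reactants: 10 2,3,6-tribromo-4,5-dimethoxybenzaldehyde
Product: 12 2,3,6-tribromo-4,5-dihydroxybenzaldehyde, via cyclic bromoborate 11 (not isolated)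
Conditions: BBr3 (4 equiv), CH2Cl2, −78 °C → rt; then H2O, 0 °C
Reagents that add atoms: none
Why: BBr3 cleavage of aryl methyl ethers (boron binds each ether oxygen and bromide removes the methyl group by SN2) should give the cyclic bromoborate 11, which water hydrolyses to the catechol; the formyl group is only complexed and returns on work-up, and the aryl bromides do not react.

**Compound list**
1 | 3,4-dimethoxythiophene | COc1cscc1OC | starting material
2 | 2-bromo-3,4-dimethoxythiophene | COc1csc(Br)c1OC | intermediate (not isolated)
3 | 2,5-dibromo-3,4-dimethoxythiophene | COc1c(Br)sc(Br)c1OC | intermediate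
4 | 2,5-dibromo-3,4-dimethoxythiophene 1-oxide | COC1=C(Br)S(=O)C(Br)=C1OC | intermediate (not isolated)
5 | 2,5-dibromo-3,4-dimethoxythiophene 1,1-dioxide | COC1=C(Br)S(=O)(=O)C(Br)=C1OC | intermediate
6 | 3,3-diethoxyprop-1-yne (propiolaldehyde diethyl acetal) | CCOC(OCC)C#C | starting material
7 | 1-bromo-3,3-diethoxyprop-1-yne | CCOC(OCC)C#CBr | intermediate
8 | 1,2,4-tribromo-3-(diethoxymethyl)-5,6-dimethoxy-7-thiabicyclo[2.2.1]hepta-2,5-diene 7,7-dioxide (racemic) | CCOC(OCC)C1=C(Br)C2(Br)C(OC)=C(OC)C1(Br)S2(=O)=O | intermediate (not isolated)
9 | 1,2,4-tribromo-3-(diethoxymethyl)-5,6-dimethoxybenzene (diethyl acetal of 10) | CCOC(OCC)c1c(Br)c(Br)c(OC)c(OC)c1Br | intermediate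
10 | 2,3,6-tribromo-4,5-dimethoxybenzaldehyde | O=Cc1c(Br)c(Br)c(OC)c(OC)c1Br | intermediate
11 | 2,4,6,7-tetrabromo-1,3,2-benzodioxaborole-5-carbaldehyde | O=Cc1c(Br)c(Br)c2OB(Br)Oc2c1Br | intermediate (not isolated)
12 | 2,3,6-tribromo-4,5-dihydroxybenzaldehyde | O=Cc1c(Br)c(O)c(O)c(Br)c1Br | target

**Step count**
Total: 6 steps. Longest linear sequence: 5 steps (steps 1, 2, 4, 5 and 6 from 1); step 3 is a one-step side branch from 6.

**Steps most likely to fail**

Step 4 (key cycloaddition). The cycloaddition may be too slow for this pairing, a diene carrying both donor and acceptor groups and a crowded internal bromoalkyne. Thermal decay of the sulfone or oligomerisation of the bromoalkyne would then take over. The fallback sets out from sulfone 5 and the unbrominated alkyne 6 and brings the third bromine in afterwards by aromatic substitution. Heating 5 with the smaller terminal alkyne 6 in o-xylene should pass through the bridged adduct 1,4-dibromo-2-(diethoxymethyl)-5,6-dimethoxy-7-thiabicyclo[2.2.1]hepta-2,5-diene 7,7-dioxide F1. Loss of SO2 from it gives 1,4-dibromo-5-(diethoxymethyl)-2,3-dimethoxybenzene F2. Hydrolysis with aqueous HCl in THF gives 2,5-dibromo-3,4-dimethoxybenzaldehyde F3. Its single free ring position lies para to the 3-methoxy group and should be brominated with Br2 and catalytic FeBr3 in acetic acid at 50 °C. This gives 10, where the route resumes.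

Step 2 (sulfur oxidation). Oxygen transfer may stall after the first oxygen, so that the S-oxide is consumed by self-cycloaddition, or the oxidant may attack the electron-rich ring carbons instead of sulfur. The fallback sets out from 3 and stops on purpose at the monoxide, which is the more reactive diene. Treatment of 3 with mCPBA (1 equiv) and BF3·OEt2 in CH2Cl2 at −20 °C should give the S-oxide 4, the Lewis acid binding the sulfoxide oxygen and holding back the second oxidation. Here 4 is isolated cold after a bicarbonate wash and warmed at once with 7 in toluene (60–80 °C). The expected adduct 1,2,4-tribromo-3-(diethoxymethyl)-5,6-dimethoxy-7-thiabicyclo[2.2.1]hepta-2,5-diene 7-oxide F4 extrudes sulfur monoxide, and the route is rejoined at 9. Diels–Alder reactions of thiophene S-oxides with alkynes followed by loss of SO are a known way to arenes.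

Step 1 (dibromination). The electron-rich dibromide may couple with itself during concentration or storage, as 2,5-dihalo-3,4-dialkoxythiophenes tend to do under traces of acid. The fallback sets out from 1 and reverses the order, so that no brominated electron-rich thiophene is handled. DMDO in acetone/CH2Cl2 (−20 °C → rt) should oxidise 1 through 3,4-dimethoxythiophene 1-oxide F5 to 3,4-dimethoxythiophene 1,1-dioxide F6. Each β-methoxy vinyl sulfone unit of this compound is an enol ether that is nucleophilic at the carbon next to sulfur. NBS (2.1 equiv, MeCN, rt) should therefore brominate the two positions in turn, through 2-bromo-3,4-dimethoxythiophene 1,1-dioxide F7, and give 5, where the route resumes.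

**Further compounds**
F1 | step 4 | 1,4-dibromo-2-(diethoxymethyl)-5,6-dimethoxy-7-thiabicyclo[2.2.1]hepta-2,5-diene 7,7-dioxide (racemic, not isolated) | CCOC(OCC)C1=CC2(Br)C(OC)=C(OC)C1(Br)S2(=O)=O
F2 | step 4 | 1,4-dibromo-5-(diethoxymethyl)-2,3-dimethoxybenzene (diethyl acetal of F3) | CCOC(OCC)c1cc(Br)c(OC)c(OC)c1Br
F3 | step 4 | 2,5-dibromo-3,4-dimethoxybenzaldehyde | O=Cc1cc(Br)c(OC)c(OC)c1Br
F4 | step 2 | 1,2,4-tribromo-3-(diethoxymethyl)-5,6-dimethoxy-7-thiabicyclo[2.2.1]hepta-2,5-diene 7-oxide (racemic, not isolated) | CCOC(OCC)C1=C(Br)C2(Br)C(OC)=C(OC)C1(Br)S2=O
F5 | step 1 | 3,4-dimethoxythiophene 1-oxide (not isolated) | COC1=CS(=O)C=C1OC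
F6 | step 1 | 3,4-dimethoxythiophene 1,1-dioxide | COC1=CS(=O)(=O)C=C1OC
F7 | step 1 | 2-bromo-3,4-dimethoxythiophene 1,1-dioxide (not isolated) | COC1=CS(=O)(=O)C(Br)=C1OC
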